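The constants describe a slow solid feeding a solution that a fast gas keeps supplied.

    gas phase ⇌ dissolved gas, rate k1*(csat - [dissolved gas]) (k1 = 20.2 h⁻¹, csat = 100 mM)
    starting material + dissolved gas → target (k2 = 2.41 M⁻¹ h⁻¹)
    dissolved gas + target → over-reacted product (k3 = 1.02 M⁻¹ h⁻¹)
    solid substrate ⇌ starting material, rate k4*(cs4 - [starting material]) while solid is left; crystals form when [starting material] > cs4 (cs4 = 1.4 M, k4 = 0.447 h⁻¹)
    target → over-reaction product (k5 = 0.128 h⁻¹)
    2 starting material → homo dimer (k6 = 0.327 M⁻¹ h⁻¹)

solid substrate 2.0 M; gas phase 100 mM (held); time 6.0 h

- east: doubling the transfer coefficient of step 1, all else as stated
- west: doubling the dissolution coefficient of step 4, all else as stated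
- south-west: doubling the saturation concentration of gas phase, all else as stated
- north-west: doubling the solubility in step 4, all else as stated

- percentages count the solid substrate that a species holds: one homo dimer counts as two
- for a step with 2 of a species take k times the square, and two of it per event
- solid, in amounts per volume of the solution: solid substrate
- at the start none of the gas is dissolved
- at the start none of the solid substrate is in solution
- run time (flask): 6.0 h

1. amount of target at 6.0 h, in percent of the solid substrate charged
2. concentration of dissolved gas in solution at 3.0 h, in percent of saturation
3. the change that raises the amount of target at 6.0 h, in percent of the solid substrate charged most ("none" if none brings more than 2 percentage points) (east / west / south-west / north-west / none)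
4. amount of target at 6.0 h, in percent of the solid substrate charged, after east

For whoever takes over the flask: solid substrate is dissolving, and starting material levels off where dissolving balances its two consuming steps, near 0.585 M with the gas at saturation. At that pace the solid lasts about 5.49 h, less than the run. The gas transfer coefficient of 20.2 h⁻¹ stands far above the 1.41 h⁻¹ drawn by starting material, so dissolved gas rests near 93.5 % of saturation.

Target starts rising at 0.141 M h⁻¹ and is lost with a pseudo-first-order constant λ = 0.230 h⁻¹. Its balance ratio is ρ = 1.05, the target over starting material at which making and losing balance at saturation. Joining that start to that balance, with starting material held at its plateau and the gas at saturation throughout, gives 22.9 % at the reading.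

Leave dissolution and solubility alone: at the plateau, each starting material goes to homo dimer at 0.382 h⁻¹ against 0.241 h⁻¹ to target. South-west lifts ρ to 1.45, so choose it; east raises the resting level of dissolved gas by about 3.37 % of itself.

The forecast, lower than this reckoning on target, gives 18.7 %, 92.4 % of saturation, south-west as best and 19.4 % after east, holding that “Doubling the gas saturation nearly doubles the rate of target formation”.

The flask gives 18.7 % target, south-west as best with a gain of 5.5 percentage points, and 19.1 % target after east. Its dissolved gas stands at 92.5 % of saturation. At 6.00 h, the flask holds 0 % solid substrate and 17.1 % starting material, less than the plateau's 29.2 %. Target over starting material there reads 1.09 against ρ of 1.05. The same flask read at 10.0 h reads 2.91, above ρ, with target down to 12.4 %.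

The rate constants are those of an exercise; the result is computed.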